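**Retrosynthetic overview**

1. Numbering: ring A is counted from the carbon bearing the aroyl group (C1; OH at C2, OMe at C4, side chain at C5), ring B is the 4-hydroxybenzoyl ring, ring C the terminal 4-hydroxyphenyl ring. The chain is Cα (on ring A C5), Cβ, Cγ (on ring C). The route rests on this C5–Cα–Cβ–Cγ–ring C unit: two benzylic methylenes around one central CH2, which is a stilbene Cα=Cγ with Cβ inserted into its central bond.
2. Last disconnection: the target is traced back to trans-1,2-diarylcyclopropane 12, whose doubly benzylic Cα–Cγ bond is cut by hydrogenolysis in the forward direction. 12 comes from triacetate 11 by methanolysis.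
3. Key disconnection: Cα–Cβ and Cβ–Cγ of 11, both made at once by zinc-carbenoid CH2 transfer from diiodomethane 10 to (E)-stilbene 9.
4. 9 is cut at ring A C5–Cα (Mizoroki–Heck coupling of bromide 7 with 4-acetoxystyrene 8). 7 comes from benzophenone 5 by bromination at C5 and acetylation, and 5 from 1,3-dimethoxybenzene 3 and acid chloride 2 by Friedel–Crafts acylation with chelation-directed loss of the C2 methyl.
5. Ring order: rings A, B and C are bought as benzene rings. The only ring formed is the cyclopropane (step 6), and it is opened again in step 8.

Key step: step 6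

Assumption: cyclopropanes 11 and 12 are carried as racemates, since both of their stereocentres are removed in step 8 and the target is achiral.

**Route**

Step 1
Reactants: 1 4-acetoxybenzoic acid
Product: 2 4-acetoxybenzoyl chloride
Conditions: (COCl)2, DMF (cat.), CH2Cl2, 0 °C to rt; concentrate, use crude
Reagents that add atoms: oxalyl chloride, O=C(Cl)C(=O)Cl
Why: Acid chloride formation through the catalytic Vilsmeier-type chloroiminium species runs without base or nucleophile, so the aryl acetate should stay intact.

Step 2
Reactants: 2 4-acetoxybenzoyl chloride; 3 1,3-dimethoxybenzene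
Product: 5 4-(2-hydroxy-4-methoxybenzoyl)phenyl acetate, via dimethoxy ketone 4 (not isolated)
Conditions: AlCl3 (3 equiv), CH2Cl2, 0 °C, then 40 °C; aq. HCl work-up
Reagents that add atoms: none
Why: Friedel–Crafts acylation should go at C4 of 3 (para to one methoxy, ortho to the other), and the aluminium chelate between the new carbonyl and the ortho methoxy oxygen is then demethylated by chloride while the para methoxy is left alone; because 3 is consumed at 0 °C before warming and ring B is acyl-deactivated, the aryl acetate should neither undergo Fries rearrangement nor find an electron-rich arene to acetylate.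

Step 3
Reactants: 5 4-(2-hydroxy-4-methoxybenzoyl)phenyl acetate
Product: 6 4-(5-bromo-2-hydroxy-4-methoxybenzoyl)phenyl acetate
Conditions: NBS (1.05 equiv), MeCN, 0 °C to rt
Reagents that add atoms: N-bromosuccinimide, O=C1CCC(=O)N1Br
Why: Electrophilic aromatic bromination should go to ring A C5, which is para to the free hydroxyl and ortho to the methoxy, because C3 is crowded between the two oxygens and ring B is deactivated by its acyl and acetoxy groups.

Step 4
Reactants: 6 4-(5-bromo-2-hydroxy-4-methoxybenzoyl)phenyl acetate
Product: 7 2-(4-acetoxybenzoyl)-4-bromo-5-methoxyphenyl acetate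
Conditions: Ac2O, pyridine, DMAP (cat.), CH2Cl2, rt
Reagents that add atoms: acetic anhydride, CC(=O)OC(C)=O
Why: DMAP-catalysed acyl transfer is strong enough to acetylate the hydrogen-bonded C2 phenol, and the product has no acidic proton left for the zinc reagent of step 6.

Step 5
Reactants: 7 2-(4-acetoxybenzoyl)-4-bromo-5-methoxyphenyl acetate; 8 4-acetoxystyrene
Product: 9 2-(4-acetoxybenzoyl)-4-[(E)-2-(4-acetoxyphenyl)ethenyl]-5-methoxyphenyl acetate
Conditions: Pd2(dba)3 (cat.), [HP(t-Bu)3]BF4 (cat.), Cy2NMe, 1,4-dioxane, 60 °C
Reagents that add atoms: none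
Why: Mizoroki–Heck coupling, in which zerovalent palladium carrying the bulky electron-rich phosphine inserts into the electron-rich, ortho-substituted C–Br bond, and syn insertion at the terminal alkene carbon followed by syn β-hydride elimination gives the E alkene; the anhydrous tertiary amine should leave the aryl acetates alone.

Step 6
Reactants: 9 (E)-stilbene triacetate; 10 diiodomethane
Product: 11 2-(4-acetoxybenzoyl)-4-[trans-2-(4-acetoxyphenyl)cyclopropyl]-5-methoxyphenyl acetate (racemic)
Conditions: Et2Zn (4 equiv), CF3CO2H (4 equiv), CH2Cl2, 0 °C; 10 (4 equiv), 0 °C; then 9, 0 °C to rt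
Reagents that add atoms: diiodomethane (compound 10), ICI
Why: Simmons–Smith cyclopropanation with the trifluoroacetate-modified zinc carbenoid CF3CO2ZnCH2I, which is made from Et2Zn, CF3CO2H and 10 before 9 is added so that no free Et2Zn meets the ketone; this more electrophilic carbenoid is the known remedy for stilbenes, which react slowly with plain Et2Zn/CH2I2. The carbenoid carbon is delivered to the Cα=Cγ bond through a concerted butterfly transition state in which zinc iodide trifluoroacetate departs as the Cα–Cβ and Cβ–Cγ bonds form. The three-membered ring Cα–Cβ–Cγ therefore closes in a single (2+1) addition and not by a stepwise ring closure. Cα and Cγ become stereocentres, and because the addition is suprafacial and stereospecific the E geometry of 9 fixes them as trans; with no chiral element present 11 forms as a racemate, which does not matter because both centres are erased in step 8. The selectivity needed is chemoselectivity for the alkene over the ketone and the three esters: the carbenoid is an electrophile, so the carbonyl groups only bind zinc (hence the excess reagent), while the ortho methoxy on ring A and the para oxygen on ring C keep the alkene nucleophilic enough.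

Step 7
Reactants: 11 racemic trans-cyclopropane triacetate
Product: 12 (4-hydroxyphenyl){2-hydroxy-5-[trans-2-(4-hydroxyphenyl)cyclopropyl]-4-methoxyphenyl}methanone (racemic)
Conditions: K2CO3 (3 equiv), MeOH, 0 °C to rt; then 1 M HCl
Reagents that add atoms: none
Why: Base-mediated transesterification removes the three aryl acetates as methyl acetate, the acceptor-free cyclopropane is inert to carbonate, and freeing the C2 hydroxyl here means the ketone enters step 8 as a hydrogen-bonded, strongly donor-conjugated carbonyl.

Step 8
Reactants: 12 racemic trans-cyclopropane triphenol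
Product: 13 (4-hydroxyphenyl){2-hydroxy-5-[3-(4-hydroxyphenyl)propyl]-4-methoxyphenyl}methanone (target)
Conditions: H2 (1–4 bar), 10% Pd/C, EtOAc, rt
Reagents that add atoms: none
Why: Catalytic hydrogenolysis of an arylcyclopropane should cut the Cα–Cγ bond, the only ring bond that is benzylic at both ends, so that Cα and Cγ each gain one hydrogen, end up 1,3 across Cβ and lose their stereochemistry, while the diaryl ketone, chelated by the C2 hydroxyl and fed by two para oxygen donors, should resist reduction in a neutral aprotic solvent as it does in routine O-debenzylations of hydroxybenzophenones.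

**Compound list**

1 | 4-acetoxybenzoic acid | CC(=O)Oc1ccc(cc1)C(=O)O | starting material
2 | 4-acetoxybenzoyl chloride | CC(=O)Oc1ccc(cc1)C(=O)Cl | intermediate
3 | 1,3-dimethoxybenzene | COc1cccc(OC)c1 | starting material
4 | 4-(2,4-dimethoxybenzoyl)phenyl acetate | COc1ccc(C(=O)c2ccc(OC(C)=O)cc2)c(OC)c1 | intermediate (not isolated)
5 | 4-(2-hydroxy-4-methoxybenzoyl)phenyl acetate | COc1ccc(C(=O)c2ccc(OC(C)=O)cc2)c(O)c1 | intermediate
6 | 4-(5-bromo-2-hydroxy-4-methoxybenzoyl)phenyl acetate | COc1cc(O)c(C(=O)c2ccc(OC(C)=O)cc2)cc1Br | intermediate
7 | 2-(4-acetoxybenzoyl)-4-bromo-5-methoxyphenyl acetate | COc1cc(OC(C)=O)c(C(=O)c2ccc(OC(C)=O)cc2)cc1Br | intermediate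
8 | 4-acetoxystyrene | C=Cc1ccc(OC(C)=O)cc1 | starting material
9 | 2-(4-acetoxybenzoyl)-4-[(E)-2-(4-acetoxyphenyl)ethenyl]-5-methoxyphenyl acetate | COc1cc(OC(C)=O)c(C(=O)c2ccc(OC(C)=O)cc2)cc1/C=C/c1ccc(OC(C)=O)cc1 | intermediate
10 | diiodomethane | ICI | starting material
11 | 2-(4-acetoxybenzoyl)-4-[trans-2-(4-acetoxyphenyl)cyclopropyl]-5-methoxyphenyl acetate, racemic, one enantiomer drawn | COc1cc(OC(C)=O)c(C(=O)c2ccc(OC(C)=O)cc2)cc1[C@@H]1C[C@H]1c1ccc(OC(C)=O)cc1 | intermediate
12 | (4-hydroxyphenyl){2-hydroxy-5-[trans-2-(4-hydroxyphenyl)cyclopropyl]-4-methoxyphenyl}methanone, racemic, one enantiomer drawn | COc1cc(O)c(C(=O)c2ccc(O)cc2)cc1[C@@H]1C[C@H]1c1ccc(O)cc1 | intermediate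
13 | (4-hydroxyphenyl){2-hydroxy-5-[3-(4-hydroxyphenyl)propyl]-4-methoxyphenyl}methanone | COc1cc(O)c(C(=O)c2ccc(O)cc2)cc1CCCc1ccc(O)cc1 | target

**Step count**

Total steps: 8. Longest linear sequence: 8 steps (1 to 13); compounds 3, 8 and 10 each enter in a single step.

**Steps most likely to fail**

Step 6. The methylene transfer may stall. The 1,2-diarylalkene is only moderately nucleophilic and its four carbonyl oxygens bind the zinc reagent, so conversion can stop short and leave alkene that is hard to separate from the cyclopropane. The fallback closes the three-membered ring on a simpler alkene and attaches it by cross-coupling; it sets out from 4-acetoxystyrene 8 and bromide 7 and comes back at 12. Compound 8 is cross-metathesised with vinylboronic acid pinacol ester ((H2IMes)(PCy3)Cl2Ru=CHPh, the second-generation Grubbs catalyst, CH2Cl2, 40 °C) to (E)-2-(4-acetoxyphenyl)ethenylboronic acid pinacol ester F1. Cyclopropanation of this alkenylboronate with diazomethane and Pd(OAc)2 (Et2O, 0 °C), a reliable reaction for this substrate class, should give racemic trans-2-(4-acetoxyphenyl)cyclopropylboronic acid pinacol ester F2. Suzuki–Miyaura coupling of F2 with 7 (Pd(OAc)2, SPhos, K3PO4, toluene–water, 90 °C) proceeds with retention at the cyclopropyl carbon. The crude product, which is triacetate 11 together with whatever has lost acetate under the basic coupling, is methanolysed as in step 7 and rejoins the route at 12.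

Step 8. The hydrogenolysis may be accompanied by reduction of the diaryl carbonyl, by cleavage of a ring bond to Cβ, or by incomplete ring opening. Each would leave material of nearly the same polarity as the target. The fallback builds the three-carbon chain without hydrogen gas; it sets out from bromide 7 and comes back at 13. 4-Allylphenyl acetate (bought, or made from 4-allylphenol and Ac2O) is hydroborated with 9-BBN-H (THF, rt) to 9-[3-(4-acetoxyphenyl)propyl]-9-borabicyclo[3.3.1]nonane F3. This is coupled in the same flask with 7 in a B-alkyl Suzuki–Miyaura reaction (PdCl2(dppf), K3PO4, DMF–THF, 50 °C) to 2-(4-acetoxybenzoyl)-4-[3-(4-acetoxyphenyl)propyl]-5-methoxyphenyl acetate F4. Methanolysis of F4 (K2CO3, MeOH, rt; then 1 M HCl) should give 13.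

Step 2. The ring B acetyl group may be lost or transferred under AlCl3, with the aryl acetate acting as an acetyl donor, and demethylation may be uneven, so that a mixture results. The fallback stops defending the acetate; it sets out from 2 and 3 and comes back at 5. The acylation and demethylation are driven to completion (AlCl3, ClCH2CH2Cl, 60 °C), and the crude mixture is methanolysed (K2CO3, MeOH) so that everything converges on (4-hydroxyphenyl)(2-hydroxy-4-methoxyphenyl)methanone F5. F5 is then acetylated only at the free ring B hydroxyl (Ac2O 1.05 equiv, pyridine, CH2Cl2, 0 °C), the chelated C2 hydroxyl being too unreactive under these conditions, which should give 5.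

**Further compounds**

F1 | step 6 | (E)-2-(4-acetoxyphenyl)ethenylboronic acid pinacol ester | CC(=O)Oc1ccc(/C=C/B2OC(C)(C)C(C)(C)O2)cc1
F2 | step 6 | trans-2-(4-acetoxyphenyl)cyclopropylboronic acid pinacol ester, racemic, one enantiomer drawn | CC(=O)Oc1ccc([C@@H]2C[C@H]2B3OC(C)(C)C(C)(C)O3)cc1
F3 | step 8 | 9-[3-(4-acetoxyphenyl)propyl]-9-borabicyclo[3.3.1]nonane | CC(=O)Oc1ccc(CCCB2C3CCCC2CCC3)cc1
F4 | step 8 | 2-(4-acetoxybenzoyl)-4-[3-(4-acetoxyphenyl)propyl]-5-methoxyphenyl acetate | COc1cc(OC(C)=O)c(C(=O)c2ccc(OC(C)=O)cc2)cc1CCCc1ccc(OC(C)=O)cc1
F5 | step 2 | (4-hydroxyphenyl)(2-hydroxy-4-methoxyphenyl)methanone | COc1ccc(C(=O)c2ccc(O)cc2)c(O)c1
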